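**Plan**
- Cuts: the O13–C1 ester (macrolactone), then C10–C11 (aldol), C7–C8 (alkylation) and C4–C5 (aldol). This gives a C1–C7 iodide, pentan-3-one (C8–C10) and a C11–C13 aldehyde.
- Forward: C1–C7 is joined to C8–C10 and then to C11–C13. No ring exists until the C9 ketone, which is δ to both O5 and O13, is folded with these two hydroxyls into a 1,7-dioxaspiro[5.5]undecane (ring A: O5, C5–C9; ring B: C9–C13, O13).
- In that spiroketal only the natural C8 and C10 epimers hold both methyl groups equatorial, so acid equilibration sets both centres from a C8 mixture. The spiroketal is then opened to the C9 dithiane and the 14-membered lactone is closed last.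
- Stereochemistry: C2 from the oxazolidinone; C4/C5 from a β-keto imide aldol; C3 from 1,3-syn reduction; C6 from the Roche ester; C12/C13 from an Evans aldol; C11 from an anti-Felkin syn-aldol; C8/C10 from the spiroketal equilibrium.

Key step: step 20

Remark: locants follow the macrolide numbering (C1 lactone carbonyl, O13 ring oxygen); TBDPS = tert-butyldiphenylsilyl, TES = triethylsilyl, Bn = benzyl; the keto triol that enters the key step is drawn as the open ketone although it should equilibrate with its hemiketals.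

**Step 1**
Reactants: 1 (S)-4-benzyl-3-propanoyl-1,3-oxazolidin-2-one; 2 propanoyl chloride
Product: 3 (S)-4-benzyl-3-[(R)-2-methyl-3-oxopentanoyl]-1,3-oxazolidin-2-one (C1–C4 β-keto imide)
Conditions: LiN(i-Pr)2, THF, −78 °C; then 2, −78 °C
Reagents that add atoms: none
Why: C-acylation of the chelated Z lithium enolate (enolate acylation) takes place on the face away from the benzyl group and sets C2, and allylic strain keeps the β-keto imide from enolising at that centre afterwards.

**Step 2**
Reactants: 4 methyl (S)-3-hydroxy-2-methylpropanoate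
Product: 5 methyl (S)-3-(benzyloxy)-2-methylpropanoate
Conditions: BnOC(=NH)CCl3, TfOH (cat.), CH2Cl2/cyclohexane, 0 °C → rt
Reagents that add atoms: benzyl 2,2,2-trichloroacetimidate, ClC(Cl)(Cl)C(=N)OCc1ccccc1
Why: Acid-catalysed imidate benzylation etherifies the base-sensitive β-hydroxy ester without touching the α-stereocentre that becomes C6.

**Step 3**
Reactants: 5 methyl (S)-3-(benzyloxy)-2-methylpropanoate
Product: 6 (S)-3-(benzyloxy)-2-methylpropanal (C5–C7 aldehyde)
Conditions: i-Bu2AlH, CH2Cl2, −78 °C; aq. potassium sodium tartrate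
Reagents that add atoms: none
Why: At −78 °C the tetrahedral aluminium hemiacetal persists until work-up, so this partial ester reduction stops at the aldehyde, which is used at once to avoid epimerisation.

**Step 4**
Reactants: 3 C1–C4 β-keto imide; 6 C5–C7 aldehyde
Product: 7 (S)-4-benzyl-3-[(2R,4R,5S,6S)-7-(benzyloxy)-5-hydroxy-2,4,6-trimethyl-3-oxoheptanoyl]-1,3-oxazolidin-2-one
Conditions: TiCl4, i-Pr2NEt, CH2Cl2, −10 °C; then 6, −78 → −40 °C
Reagents that add atoms: none
Why: In this titanium-mediated syn,syn aldol of a β-keto imide the chelated Z enolate reacts through a Zimmerman–Traxler chair on the face set by the C2 methyl group (C4 syn to C2, C5 syn to C4), and a Z enolate attacks the α-methyl aldehyde in the anti-Felkin sense, which gives the C5/C6 anti relation.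

**Step 5**
Reactants: 7 aldol adduct
Product: 8 (S)-4-benzyl-3-[(2R,3S,4R,5S,6S)-7-(benzyloxy)-3,5-dihydroxy-2,4,6-trimethylheptanoyl]-1,3-oxazolidin-2-one
Conditions: Zn(BH4)2, CH2Cl2/Et2O, −20 °C
Reagents that add atoms: none
Why: Chelation-controlled 1,3-syn reduction, in which zinc ties the C5 hydroxyl and the C3 ketone into a six-membered chelate and hydride arrives from its open face, sets C3 syn to C5.

**Step 6**
Reactants: 8 3,5-syn diol
Product: 9 3,5-bis-O-TES ether of 8 (C2–C6 unchanged)
Conditions: Et3SiOTf, 2,6-lutidine, CH2Cl2, −78 → 0 °C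
Reagents that add atoms: triethylsilyl trifluoromethanesulfonate, CC[Si](CC)(CC)OS(=O)(=O)C(F)(F)F
Why: Silyl triflate with a hindered base silylates both hindered secondary hydroxyls at low temperature before the C5 hydroxyl can lactonise onto the imide.

**Step 7**
Reactants: 9 bis-TES imide
Product: 10 C1–C7 primary alcohol: 7-(benzyloxy)-2,4,6-trimethyl-3,5-bis(triethylsilyloxy)heptan-1-ol (C2–C6 as in 8)
Conditions: LiBH4, EtOH (1 equiv), Et2O, 0 °C
Reagents that add atoms: none
Why: Reductive cleavage of the N-acyl oxazolidinone at the exocyclic carbonyl gives the C1 alcohol and frees the auxiliary without disturbing C2.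

**Step 8**
Reactants: 10 C1 alcohol
Product: 11 1-O-TBDPS ether of 10
Conditions: t-BuPh2SiCl, imidazole, DMF, rt
Reagents that add atoms: tert-butyl(chloro)diphenylsilane, CC(C)(C)[Si](Cl)(c1ccccc1)c1ccccc1
Why: Routine silylation of the primary alcohol installs a group that should outlast the later acid, Lewis acid and buffered fluoride steps and can still be removed by fluoride beside a dithiane.

**Step 9**
Reactants: 11 fully protected C1–C7 fragment
Product: 12 C7 alcohol (1-O-TBDPS; 3,5-bis-O-TES)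
Conditions: H2 (1 atm), Pd/C, EtOAc, rt
Reagents that add atoms: none
Why: Hydrogenolysis in a non-protic solvent removes the only benzyl ether present and spares the silyl ethers.

**Step 10**
Reactants: 12 C7 alcohol
Product: 13 C1–C7 iodide (7-iodo; 1-O-TBDPS; 3,5-bis-O-TES; C2–C6 as in 8)
Conditions: I2, PPh3, imidazole, CH2Cl2, 0 °C → rt
Reagents that add atoms: iodine, II
Why: Appel-type iodination through the alkoxyphosphonium iodide is an SN2 displacement at the primary C7 and touches no stereocentre.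

**Step 11**
Reactants: 14 pentan-3-one
Product: 15 pentan-3-one N,N-dimethylhydrazone
Conditions: Me2NNH2, AcOH (cat.), EtOH, reflux
Reagents that add atoms: 1,1-dimethylhydrazine, CN(C)N
Why: Condensation gives the hydrazone, whose azaenolate alkylates unactivated β-branched primary iodides far more cleanly than a ketone enolate does.

**Step 12**
Reactants: 15 pentan-3-one N,N-dimethylhydrazone; 13 C1–C7 iodide
Product: 17 C1–C10 ethyl ketone (9-oxo; 1-O-TBDPS; 3,5-bis-O-TES; both C8 epimers), via alkylated dimethylhydrazone 16 (not isolated)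
Conditions: LiN(i-Pr)2, THF, 0 °C; 13, −78 °C → rt; then aq. Cu(OAc)2, rt
Reagents that add atoms: water, O
Why: Azaenolate alkylation of the lithiated hydrazone forms C7–C8 by SN2 with no facial control, so C8 is made as both epimers on purpose, and Cu(OAc)2-assisted hydrolysis returns the ketone under near-neutral conditions.

**Step 13**
Reactants: 1 (S)-4-benzyl-3-propanoyl-1,3-oxazolidin-2-one; 18 acetaldehyde
Product: 19 (S)-4-benzyl-3-[(2S,3R)-3-hydroxy-2-methylbutanoyl]-1,3-oxazolidin-2-one
Conditions: Bu2BOTf, Et3N, CH2Cl2, 0 °C; 18, −78 → 0 °C; H2O2, pH 7 buffer, MeOH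
Reagents that add atoms: none
Why: In the Evans syn-aldol the Z boron enolate adds through a Zimmerman–Traxler chair on the face opposite the benzyl group, which sets C12 and C13.

**Step 14**
Reactants: 19 Evans aldol adduct
Product: 20 (2S,3R)-3-hydroxy-N-methoxy-N,2-dimethylbutanamide
Conditions: MeNH(OMe)·HCl, AlMe3, CH2Cl2, −20 °C → rt
Reagents that add atoms: N,O-dimethylhydroxylamine hydrochloride, CNOC.Cl
Why: The aluminium amide transamidates the β-hydroxy imide at the exocyclic carbonyl (Weinreb amide formation) with help from the free hydroxyl.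

**Step 15**
Reactants: 20 Weinreb amide
Product: 21 (2S,3R)-N-methoxy-N,2-dimethyl-3-(triethylsilyloxy)butanamide
Conditions: Et3SiCl, imidazole, CH2Cl2, 0 °C → rt
Reagents that add atoms: chlorotriethylsilane, CC[Si](Cl)(CC)CC
Why: Routine silylation of the secondary alcohol gives the O13 ether that is later removed together with the O3 and O5 silyl groups.

**Step 16**
Reactants: 21 silylated Weinreb amide
Product: 22 (2S,3R)-2-methyl-3-(triethylsilyloxy)butanal (C11–C13 aldehyde)
Conditions: i-Bu2AlH, THF, −78 °C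
Reagents that add atoms: none
Why: Hydride adds once because the chelated tetrahedral intermediate of the Weinreb amide survives until work-up, so the aldehyde is obtained without over-reduction.

**Step 17**
Reactants: 17 C1–C10 ethyl ketone; 22 C11–C13 aldehyde
Product: 23 C1–C13 aldol adduct (11-hydroxy-9-ketone; 1-O-TBDPS; 3,5,13-tris-O-TES; C10–C13 as in the target; both C8 epimers)
Conditions: Bu2BOTf, i-Pr2NEt, CH2Cl2, −78 → 0 °C; 22, −78 → −20 °C; H2O2, pH 7 buffer, MeOH, 0 °C
Reagents that add atoms: none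
Why: In this boron-mediated syn-aldol the ketone is enolised on its ethyl side to the Z enolate (Zimmerman–Traxler chair, C10/C11 syn), and a Z enolate adds to the α-methyl aldehyde on the anti-Felkin face to avoid a syn-pentane contact, which sets C11 anti to C12, the one new centre that step 20 cannot repair.

**Step 18**
Reactants: 23 aldol adduct
Product: 24 11-O-benzyl ether of 23
Conditions: 2-benzyloxy-1-methylpyridinium triflate, MgO, PhCF3, 83 °C
Reagents that add atoms: 2-(benzyloxy)-1-methylpyridinium trifluoromethanesulfonate, C[n+]1ccccc1OCc1ccccc1.[O-]S(=O)(=O)C(F)(F)F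
Why: The pyridinium salt transfers benzyl as a cation equivalent under neutral MgO-buffered conditions (Dudley benzylation), so the β-hydroxy ketone is etherified without retro-aldol cleavage or loss of silyl ethers.

**Step 19**
Reactants: 24 benzyl ether
Product: 25 keto triol (3,5,13-trihydroxy-9-ketone; 1-O-TBDPS; 11-O-Bn; both C8 epimers)
Conditions: HF·pyridine, pyridine, THF, 0 °C → rt
Reagents that add atoms: none
Why: Buffered fluoride cleaves the three secondary triethylsilyl ethers much faster than the primary TBDPS ether (selective desilylation), and the weakly acidic medium should stop at the ketone and its hemiketals.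

**Step 20**
Reactants: 25 keto triol (both C8 epimers)
Product: 26 5,9:9,13-spiroketal (1,7-dioxaspiro[5.5]undecane; 1-O-TBDPS; 3-OH; 11-O-Bn; C8 and C10 as in the target)
Conditions: CSA (0.3 equiv), CH2Cl2, rt → 40 °C, until the isomer ratio is constant
Reagents that add atoms: none
Why: Acid converts the C9 ketone and one δ-hydroxyl into a hemiketal, ionisation gives a cyclic oxocarbenium ion and the second δ-hydroxyl adds to it, which is the classical thermodynamic spiroketalisation of a dihydroxy ketone; here it is held under acid so that the rings reopen to the endocyclic enol ethers (C8=C9 and C9=C10) and C8 and C10 epimerise by reprotonation, as is known for centres α to a spiro carbon. Ring A (O5, C5–C9) closes 6-exo-trig on the carbonyl or oxocarbenium carbon and ring B (C9–C13, O13) closes 6-exo-trig in the same way. C9 is set by the double anomeric effect, each ring oxygen lying axial on the other ring. C10 is set by ring B, whose fixed C11, C12 and C13 substituents define one chair in which only the natural C10 methyl is equatorial and escapes a 1,3-diaxial clash with the axial C12 methyl. C8 is set by ring A, where the equatorial C5 chain and C6 methyl define the chair and an axial C8 methyl would run into the C10 methyl in a syn-pentane contact. Only thermodynamic selectivity is needed, and it is secured by the five non-epimerisable centres C5, C6, C11, C12 and C13 together with the anomeric effect, while the free C3 hydroxyl cannot reach C9 in a ring smaller than eight and stays a spectator.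

**Step 21**
Reactants: 26 spiroketal
Product: 27 C9 1,3-dithiane 3,5,13-triol (1-O-TBDPS; 11-O-Bn)
Conditions: HS(CH2)3SH, BF3·OEt2, CH2Cl2, −40 → 0 °C
Reagents that add atoms: propane-1,3-dithiol, SCCCS
Why: Lewis acid opens the spiroketal to the oxocarbenium ion and the dithiol captures it twice (transthioketalisation of a ketal), which frees O5 and O13 and locks C8 and C10 because they are no longer α to a carbonyl.

**Step 22**
Reactants: 27 dithiane triol
Product: 28 3,5-O-benzylidene acetal of 27 (phenyl equatorial; 13-OH free)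
Conditions: PhCH(OMe)2, CSA (cat.), CH2Cl2, rt
Reagents that add atoms: benzaldehyde dimethyl acetal, COC(OC)c1ccccc1
Why: Acid-catalysed transacetalisation picks the syn-1,3-diol at C3/C5 and forms the six-membered acetal with phenyl equatorial under thermodynamic control, while the isolated C13 hydroxyl has no partner and any mixed acetal there falls apart on work-up.

**Step 23**
Reactants: 28 benzylidene acetal
Product: 29 1,13-diol (C9 dithiane; 3,5-O-benzylidene; 11-O-Bn)
Conditions: Bu4NF, AcOH, THF, 0 °C → rt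
Reagents that add atoms: none
Why: Buffered fluoride removes the TBDPS ether (desilylation) and leaves acetal, dithiane and benzyl ether untouched.

**Step 24**
Reactants: 29 1,13-diol
Product: 31 seco acid (C1 acid; 13-OH), via C1 aldehyde 30 (not isolated)
Conditions: TEMPO (cat.), PhI(OAc)2, CH2Cl2/H2O, rt
Reagents that add atoms: water, O
Why: The oxoammonium-mediated oxidation with PhI(OAc)2 as terminal oxidant takes the primary alcohol through the aldehyde hydrate to the acid, leaves the hindered secondary C13 alcohol alone and is known to tolerate thioacetal sulfur.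

**Step 25**
Reactants: 31 seco acid
Product: 33 14-membered lactone (C9 dithiane; 3,5-O-benzylidene; 11-O-Bn), via mixed anhydride 32 (not isolated)
Conditions: 2,4,6-Cl3C6H2COCl, Et3N, THF, rt; then slow addition to DMAP, toluene, 80 °C (high dilution)
Reagents that add atoms: none
Why: Yamaguchi macrolactonisation acylates O13 through the mixed anhydride and the acylpyridinium ion, with the 3,5-acetal bending the C1–C6 segment toward the hydroxyl end and the dithiane shielding C8 and C10 from base.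

**Step 26**
Reactants: 33 dithiane lactone
Product: 34 3,5-O-benzylidene-11-O-benzyl-8,8a-deoxyoleandolide (C9 ketone)
Conditions: MeI, CaCO3, MeCN/H2O, 40 °C
Reagents that add atoms: water, O
Why: S-Methylation turns the dithiane into a sulfonium leaving group and water hydrolyses the resulting thionium ion (alkylative dethioketalisation) under carbonate buffer, so C8 and C10 are not enolised.

**Step 27**
Reactants: 34 protected macrolide
Product: 35 8,8a-deoxyoleandolide
Conditions: H2 (1 atm), Pd(OH)2/C, EtOAc/i-PrOH, rt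
Reagents that add atoms: none
Why: Hydrogenolysis cleaves the C11 benzyl ether and the benzylidene acetal in one operation under neutral conditions, now that sulfur is gone, and leaves the ketone, the lactone and all ten stereocentres alone.

**Compound list**
1 | (S)-4-benzyl-3-propanoyl-1,3-oxazolidin-2-one | CCC(=O)N1[C@@H](Cc2ccccc2)COC1=O | starting material
2 | propanoyl chloride | CCC(=O)Cl | starting material
3 | (S)-4-benzyl-3-[(R)-2-methyl-3-oxopentanoyl]-1,3-oxazolidin-2-one | CCC(=O)[C@@H](C)C(=O)N1[C@@H](Cc2ccccc2)COC1=O | intermediate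
4 | methyl (S)-3-hydroxy-2-methylpropanoate | COC(=O)[C@@H](C)CO | starting material
5 | methyl (S)-3-(benzyloxy)-2-methylpropanoate | COC(=O)[C@@H](C)COCc1ccccc1 | intermediate
6 | (S)-3-(benzyloxy)-2-methylpropanal | O=C[C@@H](C)COCc1ccccc1 | intermediate
7 | (S)-4-benzyl-3-[(2R,4R,5S,6S)-7-(benzyloxy)-5-hydroxy-2,4,6-trimethyl-3-oxoheptanoyl]-1,3-oxazolidin-2-one | O=C1OC[C@H](Cc2ccccc2)N1C(=O)[C@H](C)C(=O)[C@H](C)[C@@H](O)[C@@H](C)COCc3ccccc3 | intermediate
8 | (S)-4-benzyl-3-[(2R,3S,4R,5S,6S)-7-(benzyloxy)-3,5-dihydroxy-2,4,6-trimethylheptanoyl]-1,3-oxazolidin-2-one | O=C1OC[C@H](Cc2ccccc2)N1C(=O)[C@H](C)[C@@H](O)[C@H](C)[C@@H](O)[C@@H](C)COCc3ccccc3 | intermediate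
9 | 3,5-bis-O-TES ether of 8 | O=C1OC[C@H](Cc2ccccc2)N1C(=O)[C@H](C)[C@@H](O[Si](CC)(CC)CC)[C@H](C)[C@@H](O[Si](CC)(CC)CC)[C@@H](C)COCc3ccccc3 | intermediate
10 | 7-(benzyloxy)-2,4,6-trimethyl-3,5-bis(triethylsilyloxy)heptan-1-ol, C2–C6 as in 8 | OC[C@H](C)[C@@H](O[Si](CC)(CC)CC)[C@H](C)[C@@H](O[Si](CC)(CC)CC)[C@@H](C)COCc1ccccc1 | intermediate
11 | 1-O-TBDPS ether of 10 | CC(C)(C)[Si](c1ccccc1)(c2ccccc2)OC[C@H](C)[C@@H](O[Si](CC)(CC)CC)[C@H](C)[C@@H](O[Si](CC)(CC)CC)[C@@H](C)COCc3ccccc3 | intermediate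
12 | C7 alcohol (1-O-TBDPS; 3,5-bis-O-TES) | CC(C)(C)[Si](c1ccccc1)(c2ccccc2)OC[C@H](C)[C@@H](O[Si](CC)(CC)CC)[C@H](C)[C@@H](O[Si](CC)(CC)CC)[C@@H](C)CO | intermediate
13 | C1–C7 iodide (1-O-TBDPS; 3,5-bis-O-TES) | CC(C)(C)[Si](c1ccccc1)(c2ccccc2)OC[C@H](C)[C@@H](O[Si](CC)(CC)CC)[C@H](C)[C@@H](O[Si](CC)(CC)CC)[C@@H](C)CI | intermediate
14 | pentan-3-one | CCC(=O)CC | starting material
15 | pentan-3-one N,N-dimethylhydrazone | CCC(=NN(C)C)CC | intermediate
16 | alkylated dimethylhydrazone (C1–C10; both C8 epimers) | CC(C)(C)[Si](c1ccccc1)(c2ccccc2)OC[C@H](C)[C@@H](O[Si](CC)(CC)CC)[C@H](C)[C@@H](O[Si](CC)(CC)CC)[C@@H](C)CC(C)C(=NN(C)C)CC | intermediate (not isolated)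
17 | C1–C10 ethyl ketone (both C8 epimers) | CC(C)(C)[Si](c1ccccc1)(c2ccccc2)OC[C@H](C)[C@@H](O[Si](CC)(CC)CC)[C@H](C)[C@@H](O[Si](CC)(CC)CC)[C@@H](C)CC(C)C(=O)CC | intermediate
18 | acetaldehyde | CC=O | starting material
19 | (S)-4-benzyl-3-[(2S,3R)-3-hydroxy-2-methylbutanoyl]-1,3-oxazolidin-2-one | O=C1OC[C@H](Cc2ccccc2)N1C(=O)[C@@H](C)[C@@H](C)O | intermediate
20 | (2S,3R)-3-hydroxy-N-methoxy-N,2-dimethylbutanamide | CON(C)C(=O)[C@@H](C)[C@@H](C)O | intermediate
21 | (2S,3R)-N-methoxy-N,2-dimethyl-3-(triethylsilyloxy)butanamide | CON(C)C(=O)[C@@H](C)[C@@H](C)O[Si](CC)(CC)CC | intermediate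
22 | (2S,3R)-2-methyl-3-(triethylsilyloxy)butanal | O=C[C@@H](C)[C@@H](C)O[Si](CC)(CC)CC | intermediate
23 | C1–C13 aldol adduct (11-hydroxy-9-ketone; 1-O-TBDPS; 3,5,13-tris-O-TES; both C8 epimers) | CC(C)(C)[Si](c1ccccc1)(c2ccccc2)OC[C@H](C)[C@@H](O[Si](CC)(CC)CC)[C@H](C)[C@@H](O[Si](CC)(CC)CC)[C@@H](C)CC(C)C(=O)[C@H](C)[C@@H](O)[C@@H](C)[C@@H](C)O[Si](CC)(CC)CC | intermediate
24 | 11-O-benzyl ether of 23 | CC(C)(C)[Si](c1ccccc1)(c2ccccc2)OC[C@H](C)[C@@H](O[Si](CC)(CC)CC)[C@H](C)[C@@H](O[Si](CC)(CC)CC)[C@@H](C)CC(C)C(=O)[C@H](C)[C@@H](OCc3ccccc3)[C@@H](C)[C@@H](C)O[Si](CC)(CC)CC | intermediate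
25 | keto triol (3,5,13-trihydroxy-9-ketone; 1-O-TBDPS; 11-O-Bn; both C8 epimers) | CC(C)(C)[Si](c1ccccc1)(c2ccccc2)OC[C@H](C)[C@@H](O)[C@H](C)[C@@H](O)[C@@H](C)CC(C)C(=O)[C@H](C)[C@@H](OCc3ccccc3)[C@@H](C)[C@@H](C)O | intermediate
26 | 5,9:9,13-spiroketal (1-O-TBDPS; 3-OH; 11-O-Bn; C8 and C10 as in the target) | CC(C)(C)[Si](c1ccccc1)(c2ccccc2)OC[C@H](C)[C@@H](O)[C@H](C)[C@@H]3[C@@H](C)C[C@@H](C)[C@@]4(O3)[C@H](C)[C@@H](OCc5ccccc5)[C@@H](C)[C@@H](C)O4 | intermediate
27 | C9 1,3-dithiane 3,5,13-triol (1-O-TBDPS; 11-O-Bn) | CC(C)(C)[Si](c1ccccc1)(c2ccccc2)OC[C@H](C)[C@@H](O)[C@H](C)[C@@H](O)[C@@H](C)C[C@@H](C)C3(SCCCS3)[C@H](C)[C@@H](OCc4ccccc4)[C@@H](C)[C@@H](C)O | intermediate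
28 | 3,5-O-benzylidene acetal of 27 (phenyl equatorial) | CC(C)(C)[Si](c1ccccc1)(c2ccccc2)OC[C@H](C)[C@H]3O[C@@H](c4ccccc4)O[C@H]([C@H]3C)[C@@H](C)C[C@@H](C)C5(SCCCS5)[C@H](C)[C@@H](OCc6ccccc6)[C@@H](C)[C@@H](C)O | intermediate
29 | 1,13-diol (C9 dithiane; 3,5-O-benzylidene; 11-O-Bn) | OC[C@H](C)[C@H]1O[C@@H](c2ccccc2)O[C@H]([C@H]1C)[C@@H](C)C[C@@H](C)C3(SCCCS3)[C@H](C)[C@@H](OCc4ccccc4)[C@@H](C)[C@@H](C)O | intermediate
30 | C1 aldehyde of 29 | O=C[C@H](C)[C@H]1O[C@@H](c2ccccc2)O[C@H]([C@H]1C)[C@@H](C)C[C@@H](C)C3(SCCCS3)[C@H](C)[C@@H](OCc4ccccc4)[C@@H](C)[C@@H](C)O | intermediate (not isolated)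
31 | seco acid (C1 acid; 13-OH) | OC(=O)[C@H](C)[C@H]1O[C@@H](c2ccccc2)O[C@H]([C@H]1C)[C@@H](C)C[C@@H](C)C3(SCCCS3)[C@H](C)[C@@H](OCc4ccccc4)[C@@H](C)[C@@H](C)O | intermediate
32 | 2,4,6-trichlorobenzoic mixed anhydride of 31 | O=C(OC(=O)[C@H](C)[C@H]1O[C@@H](c2ccccc2)O[C@H]([C@H]1C)[C@@H](C)C[C@@H](C)C3(SCCCS3)[C@H](C)[C@@H](OCc4ccccc4)[C@@H](C)[C@@H](C)O)c5c(Cl)cc(Cl)cc5Cl | intermediate (not isolated)
33 | 14-membered lactone (C9 dithiane; 3,5-O-benzylidene; 11-O-Bn) | O=C1[C@H](C)[C@H]2O[C@@H](c3ccccc3)O[C@H]([C@H]2C)[C@@H](C)C[C@@H](C)C4(SCCCS4)[C@H](C)[C@@H](OCc5ccccc5)[C@@H](C)[C@@H](C)O1 | intermediate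
34 | 3,5-O-benzylidene-11-O-benzyl-8,8a-deoxyoleandolide | O=C1[C@H](C)[C@H]2O[C@@H](c3ccccc3)O[C@H]([C@H]2C)[C@@H](C)C[C@@H](C)C(=O)[C@H](C)[C@@H](OCc4ccccc4)[C@@H](C)[C@@H](C)O1 | intermediate
35 | 8,8a-deoxyoleandolide | C[C@@H]1[C@@H](O)[C@@H](C)C[C@@H](C)C(=O)[C@H](C)[C@@H](O)[C@@H](C)[C@@H](C)OC(=O)[C@H](C)[C@H]1O | target

**Step count**
Total: 27 steps. Longest linear sequence: 21 steps (steps 2–10, 12 and 17–27, from 4).

**Steps most likely to fail**

Step 20. Proton loss from the oxocarbenium ion toward the more substituted C8 may be slow, so that equilibration at C8 stalls short of the thermodynamic mixture; the C9=C10 enol ether may also ionise at C11 and lose benzyl alcohol. The fallback sets C8 by auxiliary control, so the spiroketal closure no longer has to epimerise anything. It sets out from 13 and 14. Pentan-3-one is condensed with (R)-1-amino-2-(methoxymethyl)pyrrolidine to the RAMP hydrazone F1. F1 is lithiated with LiN(i-Pr)2 and alkylated with 13 (Enders alkylation, the R auxiliary giving the 8R centre for a CH2R electrophile) to the (8R)-hydrazone F2, which is cleaved with aqueous Cu(OAc)2 to the (8R)-ethyl ketone F3. F3 is carried through the conditions of steps 17, 18 and 19 as single 8R isomers: the (8R)-aldol adduct F4, the (8R)-benzyl ether F5 and the (8R)-keto triol F6. F6 closes with PPTS in CH2Cl2 at room temperature and the sequence comes back to the route at 26.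

Step 21. The ring-opened oxocarbenium or thionium ion sits between two branched carbons, so proton loss (which would scramble C8 or C10) may compete with sulfur capture, or the exchange may stop at the monothio ketal. The fallback replaces acid-promoted exchange with a free thiol by silicon-transfer exchange, in which O–Si bond formation drives the opening and no protic acid is present. It sets out from 26, which is treated with Me3SiS(CH2)3SSiMe3 and catalytic ZnI2 in Et2O/CH2Cl2. This should give the dithiane with O3, O5 and O13 as silyl ethers, the tris(trimethylsilyl) ether F7. K2CO3 in MeOH then removes the three trimethylsilyl groups and the sequence comes back to the route at 27.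

Step 25. Without a 9,11-tether, and with the bulky dithiane holding C8–C10 extended, intermolecular acylation may outrun ring closure and give oligomers. The fallback cyclises a different substrate, the keto acid with an sp2 C9, at room temperature to limit epimerisation at C8 and C10. It sets out from 29. The dithiane is removed first (MeI, CaCO3, MeCN/H2O) to give the keto diol F8, which may sit partly as its 9,13-hemiketal. TEMPO/PhI(OAc)2, now with no sulfur present, gives the keto acid F9. Shiina macrolactonisation (2-methyl-6-nitrobenzoic anhydride, DMAP, CH2Cl2, rt, slow addition) proceeds through the mixed anhydride F10 and the sequence comes back to the route at 34.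

**Further compounds**
F1 | step 20 | pentan-3-one RAMP hydrazone, (R)-2-(methoxymethyl)-N-(pentan-3-ylidene)pyrrolidin-1-amine | CCC(=NN1CCC[C@@H]1COC)CC
F2 | step 20 | (8R)-alkylated RAMP hydrazone (C1–C10; 1-O-TBDPS; 3,5-bis-O-TES) | CC(C)(C)[Si](c1ccccc1)(c2ccccc2)OC[C@H](C)[C@@H](O[Si](CC)(CC)CC)[C@H](C)[C@@H](O[Si](CC)(CC)CC)[C@@H](C)C[C@@H](C)C(=NN3CCC[C@@H]3COC)CC
F3 | step 20 | (8R)-C1–C10 ethyl ketone | CC(C)(C)[Si](c1ccccc1)(c2ccccc2)OC[C@H](C)[C@@H](O[Si](CC)(CC)CC)[C@H](C)[C@@H](O[Si](CC)(CC)CC)[C@@H](C)C[C@@H](C)C(=O)CC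
F4 | step 20 | (8R)-aldol adduct (single isomer of 23) | CC(C)(C)[Si](c1ccccc1)(c2ccccc2)OC[C@H](C)[C@@H](O[Si](CC)(CC)CC)[C@H](C)[C@@H](O[Si](CC)(CC)CC)[C@@H](C)C[C@@H](C)C(=O)[C@H](C)[C@@H](O)[C@@H](C)[C@@H](C)O[Si](CC)(CC)CC
F5 | step 20 | (8R)-benzyl ether (single isomer of 24) | CC(C)(C)[Si](c1ccccc1)(c2ccccc2)OC[C@H](C)[C@@H](O[Si](CC)(CC)CC)[C@H](C)[C@@H](O[Si](CC)(CC)CC)[C@@H](C)C[C@@H](C)C(=O)[C@H](C)[C@@H](OCc3ccccc3)[C@@H](C)[C@@H](C)O[Si](CC)(CC)CC
F6 | step 20 | (8R)-keto triol (single isomer of 25) | CC(C)(C)[Si](c1ccccc1)(c2ccccc2)OC[C@H](C)[C@@H](O)[C@H](C)[C@@H](O)[C@@H](C)C[C@@H](C)C(=O)[C@H](C)[C@@H](OCc3ccccc3)[C@@H](C)[C@@H](C)O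
F7 | step 21 | 3,5,13-tris(trimethylsilyl) ether of 27 | CC(C)(C)[Si](c1ccccc1)(c2ccccc2)OC[C@H](C)[C@@H](O[Si](C)(C)C)[C@H](C)[C@@H](O[Si](C)(C)C)[C@@H](C)C[C@@H](C)C3(SCCCS3)[C@H](C)[C@@H](OCc4ccccc4)[C@@H](C)[C@@H](C)O[Si](C)(C)C
F8 | step 25 | keto diol (9-ketone; 1,13-diol; 3,5-O-benzylidene; 11-O-Bn) | OC[C@H](C)[C@H]1O[C@@H](c2ccccc2)O[C@H]([C@H]1C)[C@@H](C)C[C@@H](C)C(=O)[C@H](C)[C@@H](OCc3ccccc3)[C@@H](C)[C@@H](C)O
F9 | step 25 | keto acid (9-ketone; C1 acid; 13-OH) | OC(=O)[C@H](C)[C@H]1O[C@@H](c2ccccc2)O[C@H]([C@H]1C)[C@@H](C)C[C@@H](C)C(=O)[C@H](C)[C@@H](OCc3ccccc3)[C@@H](C)[C@@H](C)O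
F10 | step 25 | 2-methyl-6-nitrobenzoic mixed anhydride of F9 | Cc1cccc([N+](=O)[O-])c1C(=O)OC(=O)[C@H](C)[C@H]2O[C@@H](c3ccccc3)O[C@H]([C@H]2C)[C@@H](C)C[C@@H](C)C(=O)[C@H](C)[C@@H](OCc4ccccc4)[C@@H](C)[C@@H](C)O
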